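The midnight run charged more starting material than the winter run, yet both consume it at about the same fractional pace. We add other capture product and target, and define the ageing constant, the natural log of the charge over the part not found in those two products, divided by time: 0.315 h⁻¹ from midnight's last reading and 0.310 h⁻¹ from winter's. So we take the turning of starting material into intermediate as the rate-limiting step in these two runs.

But spring stalls at 52.1% of other capture product, and its second nucleophile allows 52.5%. In spring the second nucleophile is the limiting reagent.

| flask | starting material | first nucleophile | second nucleophile | remark | time |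
|---|---|---|---|---|---|
| midnight | 0.40 M | 0.44 M | 0.42 M | run made earlier |  |
| winter | 0.20 M | 0.44 M | 0.42 M | run made earlier |  |
| spring | 0.80 M | 0.44 M | 0.42 M | run made earlier |  |
| oak | 0.40 M | 0.440 M | 0.420 M (fed, over 2.0 h) | all else is in the flask from the start; the feed brings no volume worth counting | 3.0 h |
| maple | 0.40 M (in portions, 3, over 2.0 h) | 0.440 M | 0.420 M | first portion at the start, last at 2.0 h | 3.0 h |
| birch | 0.40 M (fed, over 2.0 h) | 0.440 M | 0.420 M | all else is in the flask from the start; the feed brings no volume worth counting | 3.0 h |
| cedar | 0.40 M | 0.440 M | 0.420 M | everything together at the start | 3.0 h |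

| run | time / h | other capture product / % | target / % |
|---|---|---|---|
| midnight | 0.200 | 4.4 | 1.2 |
| midnight | 0.667 | 17.4 | 1.8 |
| midnight | 1.00 | 25.8 | 1.6 |
| midnight | 1.50 | 36.2 | 2.1 |
| midnight | 2.50 | 53.0 | 2.1 |
| midnight | 3.00 | 59.1 | 2.0 |
| winter | 0.250 | 5.9 | 2.1 |
| winter | 0.500 | 13.1 | 1.9 |
| winter | 0.833 | 21.7 | 2.0 |
| winter | 1.33 | 33.2 | 1.6 |
| winter | 2.00 | 45.9 | 0.7 |
| winter | 4.00 | 70.4 | 0.7 |
| spring | 0.250 | 6.1 | 2.1 |
| spring | 0.667 | 17.0 | 2.4 |
| spring | 1.33 | 31.8 | 3.2 |
| spring | 2.00 | 43.0 | 3.5 |
| spring | 3.00 | 50.8 | 6.5 |
| spring | 4.00 | 52.1 | 10.7 |

(scatter of a reading: 0.3 percentage points)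

- steps under discussion: starting material <-> intermediate; first nucleophile + intermediate <-> target; second nucleophile + intermediate -> other capture product; first nucleophile + target -> over-reaction product

* the flask that comes out highest in amount of other capture product, in percent of the starting material charged; "all alike" if 1.5 percentage points covers them all (oak / maple / birch / cedar / all alike)
* amount of other capture product at the end, in percent of the starting material charged, oak
* amount of other capture product at the end, in percent of the starting material charged, maple
* amount of other capture product at the end, in percent of the starting material charged, birch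
* amount of other capture product at the end, in percent of the starting material charged, cedar

Cedar repeats midnight, so we expect 59.1%. Birch and maple bring the charge in late, so each part ages from its own entry. We apply the ageing constant to each part, average, and subtract midnight's 2.0% of target. That gives 43.8% for birch and 42.9% for maple.

Oak needs a ratio in which time drops out. Its feed brings 0.210 M h⁻¹, while starting material first demands 0.126 M h⁻¹, so supply over demand is 1.67. So we place oak a little below cedar: oak's feed outruns that first demand, but oak's second nucleophile starts the run at nothing, while cedar's starts at 0.420 M.

The forecast names cedar highest, with 59.2% for cedar, 56% for oak, 44.5% for birch and 44% for maple. Its grounds for the late flasks: “Birch and maple simply age the material less”.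

The flasks give 59.0% for cedar, 56.0% for oak, 44.3% for birch and 43.3% for maple, so cedar is highest.

    starting material ⇌ intermediate (K = 0.204, k = 0.00576 min⁻¹)
    first nucleophile + intermediate ⇌ target (K = 34.8 M⁻¹, k = 19.6 M⁻¹ min⁻¹)
    second nucleophile + intermediate → other capture product (k = 8.46 M⁻¹ min⁻¹)
    first nucleophile + target → over-reaction product (k = 0.0229 M⁻¹ min⁻¹)

In oak at 1.50 h, with the feed still running, capture had reached 31.7% of other capture product while over-reaction product stood at 4.51%. By 3.00 h, oak held 6.08% of over-reaction product against cedar's 3.32%, and 36.2% of starting material against cedar's 35.9%. The ageing constant gave birch 43.8%, and birch gave 44.3%. A neighbour of cedar charged with 0.68 M of starting material reached 59.0% in other capture product and target, against 61.1% from the ageing constant.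

The numbers in the tables come from a simulation for substances that don't exist.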